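## Structural features

The target is a dimer of two 2,3-trans-flavan-3-ols. The upper robinetinidol unit has ring A with a single hydroxyl at C7, pyran ring C, and pyrogallol ring B at C2. The lower gallocatechin unit has phloroglucinol-type ring D, pyran ring F, and pyrogallol ring B' at C2'. One sp3–sp2 bond, C4 (ring C) to C8' (ring D), joins them. Ring C carries three contiguous stereocentres in the all-trans arrangement (2R,3S,4S: ring B and ring D on the α face, the C3 hydroxyl on the β face). Ring F carries the adjacent pair C2'/C3' (2R,3S), which is the pair found in (+)-gallocatechin. The nine phenolic hydroxyls, six of them in two pyrogallol rings, make the free compound sensitive to air and base, and the benzylic C2–O1, C2'–O1' and C4–C8' bonds are sensitive to acid, so the phenols must stay masked until a neutral last step. The real difficulty is the junction: the bond must go to C8' and not C6', ring D must end up trans to the C3 oxygen, and C2, C3 and C4 must be set relative to a lower unit that is too remote to direct them. The key step exploits the fact that O1–C8a–C4a–C4 of ring C is the skeleton of an ortho-quinone methide of ring A (C4 exocyclic and already bonded to C8'), while C2–C3 is the skeleton of a trans-styrene carrying ring B.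

## Logic of the disconnections

**15 to 14.** The ten O–CH2Ph bonds are cut last in the analysis. One ether type masks every phenol and the C3' alcohol and is removed under neutral conditions. The gain is that all earlier chemistry is done on a non-oxidisable, organic-soluble compound. The demand is that hydrogenolysis cleaves ten ethers without touching the ring benzylic C–O bonds.

**14 to 13.** The C3–O bond is traced back to a C3–B bond. An oxygen on the two-carbon partner would make it an enol ether, which attacks a quinone methide through its aryl-bearing carbon and would give the wrong regiochemistry. Boron is a placeholder that leaves the aryl group in charge of polarity and is exchanged for oxygen with retention. The demand is an oxidation that outruns β-elimination of O1.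

**13 to 9 and 11 (through 12).** O1–C2 and C3–C4 are cut. This opens ring C, removes all three of its stereocentres, and splits the molecule into two pieces of comparable size. The demand is high: the boron-bearing carbon must bond to C4, ring B must sit endo, and one face of 12 must be chosen by the catalyst. The acid that makes 12 must not let it condense with the free C6' of ring D or C6 of ring A.

**9 to 8.** The phenol O–allyl bond is cut. The phenol has to be masked during the organolithium step and freed without acid, because 9 ionises very easily. The demand is a neutral deallylation that does not transfer allyl to the electron-rich ring.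

**8 to 4 and 6 (through 7).** The bond between the carbinol carbon (future C4) and C8' is cut. Making it by addition of an aryl anion to an aldehyde fixes the junction at C8', because the metal sits where the bromine was. The carbinol configuration is irrelevant, since it is erased in 12. The demand is that halogen–metal exchange beats benzylic deprotonation.

**4 to 3 to 2 to 1.** The C8'–Br bond and six O–benzyl bonds are cut. Both stereocentres of ring F are bought with 1. The demands are C8 selectivity in bromination and no epimerisation at C2' under base.

**6 to 5.** One O–allyl bond is cut; the demand is only clean O-alkylation.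

**11 to 10.** The C=C bond is cut by olefination back to the aldehyde and a gem-diborylmethane. This makes 11 in one step instead of two (alkyne formation, then hydroboration). The demand is E geometry.

## Other disconnections considered

**Alternative 1:** The cut runs through ring D (C7'–C8' and C4a'–C8a', with C6'–C7' closing in the same cascade), so the lower aromatic ring is built onto a finished upper unit. In the forward step the C4 ynol silyl ether A1 would be heated with the 3-benzyloxy-2-cinnamylcyclobutenone A2. Ring opening to a vinylketene, [2+2] addition to the alkyne, a second ring opening and a six-electron electrocyclisation would give the resorcinol monosilyl ether A3.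

- In its favour: the junction is regiospecific by construction, and no cation is involved, so self-condensation cannot occur. Benzannulation of siloxyalkynes is an established reaction type, so on mechanistic security it is the better of the two plans.
- Against it here: A1 needs a complete 3,4-trans C4-alkynylated robinetinidol, so the three ring C stereocentres must come from another chiral source, followed by homologation to the ynol ether at a hindered benzylic carbon. A2 is itself a multistep compound. After A3, ring F is still missing (benzylation of the C7' hydroxyl, asymmetric dihydroxylation of the cinnamyl alkene, desilylation, cyclisation with inversion at C2'), so C2' and C3' are made by reagent control although they are available in gallocatechin.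
- Comparison: on regiochemistry of the junction it is the equal of the chosen plan. On step economy it is clearly longer and less convergent.

**Alternative 2:** The cut is C4'–C4a' of ring F. In the forward step a Lewis acid (SnCl4 or BF3·OEt2) would activate the terminal epoxide of the aryl ether A4, and C4a' of ring D would attack the CH2 terminus to give A5 with a free C3' hydroxyl.

- In its favour: the step creates no stereocentre (C3' comes from the epoxide), it is intramolecular, and epoxide–arene cyclisation to chroman-3-ols is a known reaction class. On precedent of the key step it is the equal or the better.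
- Against it here: A4 contains a benzylic aryl ether at C2' on a phenol flanked by the bulky C4 substituent. That bond must be made with clean inversion and is prone to ionise, both when it is made and under the acid of the key step. Attack at the internal epoxide carbon would give a dihydrobenzofuran. Above all, the step builds the easy ring: the C4–C8' bond and the ring C stereocentres must already exist, so the hard problem is moved rather than solved.
- Comparison: the chosen plan spends its key step on the hard ring and takes the easy one intact from the chiral pool. Alternative 2 is longer because the lower unit is rebuilt.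

**Alternative 3:** The cut is the C2=C3 bond of a flav-2-ene. In the forward step the diene A6 (C4 bearing ring D and a vinyl group, the ring A oxygen bearing a 1-arylvinyl group) would undergo ring-closing metathesis with a second-generation Grubbs ruthenium carbene to give A7 and ethylene. Hydroboration–oxidation anti to ring D would then add H to C2 and OH to C3 in a syn sense, giving the all-trans array.

- In its favour: conditions are neutral, and the ring C stereocentres are relayed from C4 by substrate control. On stereochemical predictability it is the better plan, because the chosen plan relies on catalyst-controlled face selection.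
- Equal points: metathesis of aryl enol ethers to 4H-chromenes is known, and both plans end with oxidation of a C3–B bond and global hydrogenolysis.
- Against it here: C4 must first be made as a single configuration of a doubly benzylic, allylic methine, which is the same asymmetric problem without the help of ring formation. That centre can be lost by ruthenium hydride-mediated alkene migration. The 1-arylvinyl ether needs methylenation of a hindered aryl ester (Cp2TiMe2), closing a trisubstituted enol ether next to a fully substituted arene is slow, and A7 is acid-labile.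
- Comparison: step count is comparable or slightly higher, and convergence is lower.

Key step: step 8

Remark on structure and name: gallocatechin has six hydroxyls and all six are benzylated in the lower unit of 8, 9, 12 and 13, so that unit is a hexa-O-benzylgallocatechin-8-yl group. A penta-O-benzyl name would not add up to the ten benzyl ethers of 13, and the hexa-O-benzyl name is used throughout.

Assumption: the route is written for the enantiomer of the phosphoric acid whose facial preference gives the 4α (4S) product; a first screen settles which one that is.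

## Route

Step 1
Reactants: 1 (+)-gallocatechin
Product: 2 5,7,3',4',5'-penta-O-benzyl-(+)-gallocatechin [(2R,3S)-5,7-bis(benzyloxy)-2-[3,4,5-tris(benzyloxy)phenyl]chroman-3-ol]
Conditions: BnBr, K2CO3, DMF, Ar, 0 °C → rt
Reagents that add atoms: benzyl bromide, BrCc1ccccc1
Why: Williamson etherification of the five phenols with a carbonate base too weak to deprotonate the C3 alcohol; under argon at room temperature the pyrogallol ring should survive and C2 should not epimerise, so both stereocentres of 1 are carried through.

Step 2
Reactants: 2 5,7,3',4',5'-penta-O-benzyl-(+)-gallocatechin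
Product: 3 3,5,7,3',4',5'-hexa-O-benzyl-(+)-gallocatechin [(2R,3S)-3,5,7-tris(benzyloxy)-2-[3,4,5-tris(benzyloxy)phenyl]chromane]
Conditions: NaH, BnBr, Bu4NI (cat.), THF/DMF, 0 °C → rt
Reagents that add atoms: benzyl bromide, BrCc1ccccc1
Why: Williamson etherification of the secondary alkoxide; with every phenol capped there is no phenoxide-driven ring opening, so C2 and C3 keep their configuration, and the ether prevents the alcohol from quenching the aryllithium of step 5.

Step 3
Reactants: 3 3,5,7,3',4',5'-hexa-O-benzyl-(+)-gallocatechin
Product: 4 8-bromo-3,5,7,3',4',5'-hexa-O-benzyl-(+)-gallocatechin (2R,3S)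
Conditions: NBS (1.05 equiv), CH2Cl2, −78 °C → 0 °C
Reagents that add atoms: N-bromosuccinimide, O=C1CCC(=O)N1Br
Why: Electrophilic aromatic bromination; in benzylated flavan-3-ols C8 of the phloroglucinol-type ring is the most nucleophilic carbon, so one equivalent of NBS at low temperature should brominate there ahead of C6 and of the less activated ring B.

Step 4
Reactants: 5 4-(benzyloxy)-2-hydroxybenzaldehyde
Product: 6 2-(allyloxy)-4-(benzyloxy)benzaldehyde
Conditions: allyl bromide, K2CO3, DMF, 50 °C
Reagents that add atoms: allyl bromide, C=CCBr
Why: Williamson O-allylation of the ortho phenol; the allyl ether tolerates an aryllithium and can later be removed under neutral conditions that spare the benzyl ethers and the acid-labile benzhydrol.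

Step 5
Reactants: 4 8-bromo-3,5,7,3',4',5'-hexa-O-benzyl-(+)-gallocatechin; 6 2-(allyloxy)-4-(benzyloxy)benzaldehyde
Product: 8 [2-(allyloxy)-4-(benzyloxy)phenyl][(2R,3S)-hexa-O-benzylgallocatechin-8-yl]methanol (both carbinol epimers), via 8-lithio-hexa-O-benzylgallocatechin 7 (not isolated)
Conditions: n-BuLi (1.05 equiv), THF, −78 °C; then 6, −78 → −40 °C; H2O quench
Reagents that add atoms: none
Why: Bromine–lithium exchange at −78 °C is faster than benzylic deprotonation and places the metal exactly at C8, so 1,2-addition of 7 to the aldehyde forms the future C4–C8' bond regiospecifically. The new carbinol centre is not controlled and need not be, because both epimers give the same planar intermediate in step 8; the quench is kept free of acid.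

Step 6
Reactants: 8 [2-(allyloxy)-4-(benzyloxy)phenyl][(2R,3S)-hexa-O-benzylgallocatechin-8-yl]methanol
Product: 9 [4-(benzyloxy)-2-hydroxyphenyl][(2R,3S)-hexa-O-benzylgallocatechin-8-yl]methanol (both carbinol epimers)
Conditions: Pd(PPh3)4 (5 mol%), morpholine (5 equiv), THF, rt; filtration through Et3N-deactivated silica
Reagents that add atoms: none
Why: Tsuji–Trost deallylation: zerovalent palladium ionises the aryl allyl ether and morpholine captures the allyl fragment, a neutral to slightly basic unmasking under which the benzhydrol is not ionised and the benzyl ethers are inert.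

Step 7
Reactants: 10 3,4,5-tris(benzyloxy)benzaldehyde
Product: 11 (E)-2-[3,4,5-tris(benzyloxy)phenyl]ethenylboronic acid pinacol ester
Conditions: CH2(Bpin)2 (1.2 equiv), lithium 2,2,6,6-tetramethylpiperidide (LiTMP, 1.2 equiv), THF, 0 °C; then 10, −78 °C → rt
Reagents that add atoms: bis(pinacolatoboryl)methane, CC1(C)OB(CB2OC(C)(C)C(C)(C)O2)OC1(C)C
Why: Boron–Wittig olefination: the lithiated gem-diborylmethane adds to the aldehyde and syn elimination of the B–O unit should give the (E)-alkenyl boronate in one step, the trans geometry being the favoured outcome with aryl aldehydes.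

Step 8
Reactants: 9 [4-(benzyloxy)-2-hydroxyphenyl][(2R,3S)-hexa-O-benzylgallocatechin-8-yl]methanol; 11 (E)-2-[3,4,5-tris(benzyloxy)phenyl]ethenylboronic acid pinacol ester
Product: 13 3-deoxy-3-(pinacolatoboryl)-7,3',4',5'-tetra-O-benzylrobinetinidol-(4α→8)-3,5,7,3',4',5'-hexa-O-benzylgallocatechin (upper unit 2S,3S,4S by sequence rule: 2α-aryl/3β-boryl/4α-aryl; lower unit 2R,3S), via ortho-quinone methide 12 (not isolated)
Conditions: 3,3'-bis(2,4,6-triisopropylphenyl)-1,1'-binaphthyl-2,2'-diyl hydrogen phosphate (10 mol%, enantiomer chosen for the 4S configuration of 13), 11 (2.5 equiv), 5 Å MS, PhMe, −20 °C → rt; 9 added slowly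
Reagents that add atoms: none
Why: Proposed new method: the phosphoric acid should ionise the doubly activated benzhydrol 9 to the hydrogen-bonded (E)-ortho-quinone methide 12, whose O=C8a–C4a=C4 unit is an electron-poor heterodiene, and the boron-bearing carbon of 11 should attack C4 while the benzylic carbon, its developing positive charge stabilised by the para-benzyloxy group of ring B and by hyperconjugation with the C–B bond, is captured by O1; the closest known reaction type is the Brønsted acid catalysed inverse-demand hetero-Diels–Alder reaction of in situ ortho-quinone methides with styrenes, which gives 2,4-cis-2,4-diarylchromans, and alkenyl boronates have not been shown as the two-electron partner. Ring C closes in an intermolecular, asynchronous [4π+2π] mode, C3–C4 leading and O1–C2 following, both bonds forming suprafacially on each component. The C2/C3 trans relation follows from the E geometry of 11, which a suprafacial addition conserves. The C2/C4 cis relation follows from the endo placement of ring B under the quinone methide with ring D in the outside (E) position, which also puts the bulky boronate exo and trans to ring D, so the all-trans 2α,3β,4α array should result. The absolute sense at C4 (which face of 12 is attacked) is not biased by the remote lower unit and must come from the chiral phosphate bound to the quinone methide oxygen. Regioselectivity requires the cation to develop at C2, which the aryl group and the β-boron effect secure; the pinacol ester is kept because it resists the oxygen-to-boron coordination that would transfer the alkenyl group with loss of boron; condensation of 12 with the free C6' of ring D is held back by slow addition of 9 to an excess of 11.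

Step 9
Reactants: 13 3-deoxy-3-(pinacolatoboryl)-deca-O-benzyl dimer
Product: 14 7,3',4',5'-tetra-O-benzylrobinetinidol-(4α→8)-3,5,7,3',4',5'-hexa-O-benzylgallocatechin (free C3 hydroxyl; upper unit 2R,3S,4S, lower unit 2R,3S)
Conditions: NaBO3·4H2O (5 equiv), THF/H2O (1:1), rt
Reagents that add atoms: sodium perborate, [Na+].[O-]OB=O
Why: Perborate oxidation of the C–B bond goes through a boron ate complex and 1,2-migration of C3 from boron to oxygen with retention, so the β-boryl group becomes the β (3S) hydroxyl; the mild, weakly basic reagent is chosen to keep β-elimination of the ring oxygen O1 in check.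

Step 10
Reactants: 14 7,3',4',5'-tetra-O-benzylrobinetinidol-(4α→8)-hexa-O-benzylgallocatechin
Product: 15 robinetinidol-(4α→8)-gallocatechin [(2R,3S,4S)-2-(3,4,5-trihydroxyphenyl)-4-[(2R,3S)-3,5,7-trihydroxy-2-(3,4,5-trihydroxyphenyl)chroman-8-yl]chroman-3,7-diol]
Conditions: H2 (1 atm), Pd(OH)2/C (20 wt%), THF/MeOH/H2O, rt; filtration and lyophilisation under Ar
Reagents that add atoms: none
Why: Hydrogenolysis of the ten benzyl ethers over Pd(OH)2 on carbon under neutral conditions; the cyclic benzylic C2–O1 and C2'–O1' bonds and the C4–C8' bond are much slower to cleave, and no stereocentre is touched.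

## Compound list

1 | (+)-gallocatechin, (2R,3S) | Oc1cc(O)c2c(c1)O[C@H](c1cc(O)c(O)c(O)c1)[C@@H](O)C2 | starting material
2 | 5,7,3',4',5'-penta-O-benzyl-(+)-gallocatechin, (2R,3S) | c1ccccc1COc1cc(OCc3ccccc3)c2c(c1)O[C@H](c1cc(OCc3ccccc3)c(OCc3ccccc3)c(OCc3ccccc3)c1)[C@@H](O)C2 | intermediate
3 | 3,5,7,3',4',5'-hexa-O-benzyl-(+)-gallocatechin, (2R,3S) | c1ccccc1COc1cc(OCc3ccccc3)c2c(c1)O[C@H](c1cc(OCc3ccccc3)c(OCc3ccccc3)c(OCc3ccccc3)c1)[C@@H](OCc1ccccc1)C2 | intermediate
4 | 8-bromo-3,5,7,3',4',5'-hexa-O-benzyl-(+)-gallocatechin, (2R,3S) | Brc1c(OCc3ccccc3)cc(OCc3ccccc3)c2c1O[C@H](c1cc(OCc3ccccc3)c(OCc3ccccc3)c(OCc3ccccc3)c1)[C@@H](OCc1ccccc1)C2 | intermediate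
5 | 4-(benzyloxy)-2-hydroxybenzaldehyde | O=Cc1ccc(OCc2ccccc2)cc1O | starting material
6 | 2-(allyloxy)-4-(benzyloxy)benzaldehyde | O=Cc1ccc(OCc2ccccc2)cc1OCC=C | intermediate
7 | 8-lithio-3,5,7,3',4',5'-hexa-O-benzylgallocatechin, (2R,3S) | [Li]c1c(OCc3ccccc3)cc(OCc3ccccc3)c2c1O[C@H](c1cc(OCc3ccccc3)c(OCc3ccccc3)c(OCc3ccccc3)c1)[C@@H](OCc1ccccc1)C2 | intermediate
8 | [2-(allyloxy)-4-(benzyloxy)phenyl][(2R,3S)-hexa-O-benzylgallocatechin-8-yl]methanol, both carbinol epimers | C=CCOc1cc(OCc2ccccc2)ccc1C(O)c1c(OCc3ccccc3)cc(OCc3ccccc3)c2c1O[C@H](c1cc(OCc3ccccc3)c(OCc3ccccc3)c(OCc3ccccc3)c1)[C@@H](OCc1ccccc1)C2 | intermediate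
9 | [4-(benzyloxy)-2-hydroxyphenyl][(2R,3S)-hexa-O-benzylgallocatechin-8-yl]methanol, both carbinol epimers | Oc1cc(OCc2ccccc2)ccc1C(O)c1c(OCc3ccccc3)cc(OCc3ccccc3)c2c1O[C@H](c1cc(OCc3ccccc3)c(OCc3ccccc3)c(OCc3ccccc3)c1)[C@@H](OCc1ccccc1)C2 | intermediate
10 | 3,4,5-tris(benzyloxy)benzaldehyde | O=Cc1cc(OCc2ccccc2)c(OCc2ccccc2)c(OCc2ccccc2)c1 | starting material
11 | (E)-2-[3,4,5-tris(benzyloxy)phenyl]ethenylboronic acid pinacol ester | CC1(C)OB(/C=C/c2cc(OCc3ccccc3)c(OCc3ccccc3)c(OCc3ccccc3)c2)OC1(C)C | intermediate
12 | (E)-3-(benzyloxy)-6-{[(2R,3S)-hexa-O-benzylgallocatechin-8-yl]methylidene}cyclohexa-2,4-dien-1-one (ortho-quinone methide of ring A) | O=C1C=C(OCc2ccccc2)C=C/C1=C\c1c(OCc3ccccc3)cc(OCc3ccccc3)c2c1O[C@H](c1cc(OCc3ccccc3)c(OCc3ccccc3)c(OCc3ccccc3)c1)[C@@H](OCc1ccccc1)C2 | intermediate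
13 | 3-deoxy-3-(pinacolatoboryl)-7,3',4',5'-tetra-O-benzylrobinetinidol-(4α→8)-hexa-O-benzylgallocatechin, upper unit (2S,3S,4S) all-trans, lower unit (2R,3S) | c1ccccc1COc1ccc2c(c1)O[C@H](c1cc(OCc3ccccc3)c(OCc3ccccc3)c(OCc3ccccc3)c1)[C@@H](B1OC(C)(C)C(C)(C)O1)[C@@H]2c1c(OCc3ccccc3)cc(OCc3ccccc3)c2c1O[C@H](c1cc(OCc3ccccc3)c(OCc3ccccc3)c(OCc3ccccc3)c1)[C@@H](OCc1ccccc1)C2 | intermediate
14 | 7,3',4',5'-tetra-O-benzylrobinetinidol-(4α→8)-3,5,7,3',4',5'-hexa-O-benzylgallocatechin, upper unit (2R,3S,4S), lower unit (2R,3S) | c1ccccc1COc1ccc2c(c1)O[C@H](c1cc(OCc3ccccc3)c(OCc3ccccc3)c(OCc3ccccc3)c1)[C@@H](O)[C@@H]2c1c(OCc3ccccc3)cc(OCc3ccccc3)c2c1O[C@H](c1cc(OCc3ccccc3)c(OCc3ccccc3)c(OCc3ccccc3)c1)[C@@H](OCc1ccccc1)C2 | intermediate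
15 | robinetinidol-(4α→8)-gallocatechin, upper unit (2R,3S,4S), lower unit (2R,3S) | Oc1ccc2c(c1)O[C@H](c1cc(O)c(O)c(O)c1)[C@@H](O)[C@@H]2c1c(O)cc(O)c2c1O[C@H](c1cc(O)c(O)c(O)c1)[C@@H](O)C2 | target

## Step count and least certain steps

Total: 10 steps. Longest linear sequence: 8 steps (1 → 2 → 3 → 4 → 8 → 9 → 13 → 14 → 15, that is steps 1, 2, 3, 5, 6, 8, 9, 10).

**Step 8 (key step).** Three processes are most likely to intervene.

- Loss of boron: after C3–C4 bond formation the β-boryl benzylic cation may shed boron instead of closing onto O1, which amounts to alkenyl transfer and leaves an open 1,3-diarylallyl phenol.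
- Poor facial selectivity: the lower unit gives no bias and the boronate has no hydrogen-bond donor to hold it to the phosphate.
- Self-condensation: Friedel–Crafts attack of the free C6' of ring D or C6 of ring A on the quinone methide.

Fallback (known chemistry, the classical flavan-3,4-diol/flavan-3-ol condensation), setting out from 3 and coming back at 14: commercial (+)-dihydrorobinetin F1 is benzylated on its four phenols (BnBr, K2CO3, DMF, rt) to the tetra-O-benzyl flavanonol F2. The ketone of F2 is reduced with NaBH4 (THF/EtOH, 0 °C) to the flavan-3,4-diol F3; both C4 epimers serve, because C4 is ionised next. F3 is treated with TMSOTf (or BF3·OEt2) in CH2Cl2 at −78 °C in the presence of an excess of 3, so that C8 of 3 captures the 7-benzyloxy-stabilised C4 cation, mainly anti to the C3 hydroxyl, and gives 14 directly. The 4β epimer and any C6-linked isomer would be removed by chromatography, and the route continues with step 10.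

**Step 9.** The ate complex formed at boron has its C3–B bond antiperiplanar to C2–O1, so β-elimination with expulsion of the ring A phenoxide (ring opening to a 1,3-diarylpropene) may compete with the 1,2-migration. The two flanking aryl groups may also slow attack at boron. Fallback, setting out from 13 and coming back at 14: 13 is converted with KHF2 (MeOH/H2O, rt) into the potassium trifluoroborate F4, which is oxidised with KHSO5 (as 2KHSO5·KHSO4·K2SO4) in acetone/H2O at rt. This is a fast oxidation with retention that needs no hydroxide or perhydroxyl anion.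

**Step 6.** The allyl–palladium intermediate may transfer allyl to a carbon of the liberated, resorcinol-type phenoxide instead of to the amine. The freed benzhydrol may also ionise and condense during isolation. Fallback without a protecting group, setting out from 4 and 5 and coming back at 9: 5 is deprotonated with LiN(SiMe3)2 (1.0 equiv, THF, −78 °C) to lithium 5-(benzyloxy)-2-formylphenolate F5. The aryllithium 7, made from 4 as in step 5, is added, and a water quench gives 9 directly. Addition of an organolithium to a salicylaldehyde phenoxide is known chemistry; it is slower than addition to 6, which is why it is held in reserve.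

**Step 10.** Cleavage of the most hindered ethers (the C3' alkyl benzyl ether and the ring D ethers next to the junction) may stall through catalyst poisoning by partly deprotected polyphenol. The pyrogallol rings may be lost to oxidation during work-up. Fallback, setting out from 14 and coming back at 15: Lewis-acid debenzylation with BCl3 and pentamethylbenzene as cation scavenger in CH2Cl2 at −78 °C, followed by a methanol quench. This removes aryl and alkyl benzyl ethers without hydrogen or metal and makes no new isolated compound.

## Further compounds

F1 | step 8 | (+)-dihydrorobinetin, (2R,3R)-3,7-dihydroxy-2-(3,4,5-trihydroxyphenyl)chroman-4-one | Oc1ccc2c(c1)O[C@H](c1cc(O)c(O)c(O)c1)[C@@H](O)C2=O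
F2 | step 8 | 7,3',4',5'-tetra-O-benzyl-(+)-dihydrorobinetin, (2R,3R) | c1ccccc1COc1ccc2c(c1)O[C@H](c1cc(OCc3ccccc3)c(OCc3ccccc3)c(OCc3ccccc3)c1)[C@@H](O)C2=O
F3 | step 8 | (2R,3S)-7-(benzyloxy)-2-[3,4,5-tris(benzyloxy)phenyl]chromane-3,4-diol, both C4 epimers | c1ccccc1COc1ccc2c(c1)O[C@H](c1cc(OCc3ccccc3)c(OCc3ccccc3)c(OCc3ccccc3)c1)[C@@H](O)C2O
F4 | step 9 | potassium trifluoroborate corresponding to 13 (C3 β-BF3K, same configuration as 13) | c1ccccc1COc1ccc2c(c1)O[C@H](c1cc(OCc3ccccc3)c(OCc3ccccc3)c(OCc3ccccc3)c1)[C@@H]([B-](F)(F)F)[C@@H]2c1c(OCc3ccccc3)cc(OCc3ccccc3)c2c1O[C@H](c1cc(OCc3ccccc3)c(OCc3ccccc3)c(OCc3ccccc3)c1)[C@@H](OCc1ccccc1)C2.[K+]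
F5 | step 6 | lithium 5-(benzyloxy)-2-formylphenolate | [Li+].[O-]c1cc(OCc2ccccc2)ccc1C=O
F0 | step 10 | none | none
A1 | alternative 1 | 3,7,3',4',5'-penta-O-benzylrobinetinidol bearing a 2-(triisopropylsilyloxy)ethynyl group on the α face of C4 | c1ccccc1COc1ccc2c(c1)O[C@H](c1cc(OCc3ccccc3)c(OCc3ccccc3)c(OCc3ccccc3)c1)[C@@H](OCc1ccccc1)[C@@H]2C#CO[Si](C(C)C)(C(C)C)C(C)C
A2 | alternative 1 | 3-(benzyloxy)-2-[(E)-3-(3,4,5-tris(benzyloxy)phenyl)prop-2-enyl]cyclobut-2-en-1-one | O=C1CC(OCc2ccccc2)=C1C/C=C/c1cc(OCc2ccccc2)c(OCc2ccccc2)c(OCc2ccccc2)c1
A3 | alternative 1 | 4-aryl robinetinidol with ring D formed (free C7' hydroxyl, C8a' triisopropylsilyl ether, C4a' cinnamyl chain) | c1ccccc1COc1ccc2c(c1)O[C@H](c1cc(OCc3ccccc3)c(OCc3ccccc3)c(OCc3ccccc3)c1)[C@@H](OCc1ccccc1)[C@@H]2c1c(O)cc(OCc3ccccc3)c(C/C=C/c3cc(OCc4ccccc4)c(OCc4ccccc4)c(OCc4ccccc4)c3)c1O[Si](C(C)C)(C(C)C)C(C)C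
A4 | alternative 2 | 4-aryl penta-O-benzylrobinetinidol whose ring D oxygen O1' carries the [3,4,5-tris(benzyloxy)phenyl](oxiranyl)methyl group (C2' and C3' in the gallocatechin configuration) | c1ccccc1COc1ccc2c(c1)O[C@H](c1cc(OCc3ccccc3)c(OCc3ccccc3)c(OCc3ccccc3)c1)[C@@H](OCc1ccccc1)[C@@H]2c1c(OCc3ccccc3)cc(OCc3ccccc3)cc1O[C@H](c1cc(OCc3ccccc3)c(OCc3ccccc3)c(OCc3ccccc3)c1)[C@@H]1CO1
A5 | alternative 2 | deca-O-benzyl dimer with free C3' hydroxyl | c1ccccc1COc1ccc2c(c1)O[C@H](c1cc(OCc3ccccc3)c(OCc3ccccc3)c(OCc3ccccc3)c1)[C@@H](OCc1ccccc1)[C@@H]2c1c(OCc3ccccc3)cc(OCc3ccccc3)c2c1O[C@H](c1cc(OCc3ccccc3)c(OCc3ccccc3)c(OCc3ccccc3)c1)[C@@H](O)C2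
A6 | alternative 3 | diene with a C4 vinyl group and a ring A 1-[3,4,5-tris(benzyloxy)phenyl]vinyl ether, C4 bonded to C8' of hexa-O-benzylgallocatechin | C=C[C@@H](c1ccc(OCc2ccccc2)cc1OC(=C)c1cc(OCc2ccccc2)c(OCc2ccccc2)c(OCc2ccccc2)c1)c1c(OCc3ccccc3)cc(OCc3ccccc3)c2c1O[C@H](c1cc(OCc3ccccc3)c(OCc3ccccc3)c(OCc3ccccc3)c1)[C@@H](OCc1ccccc1)C2
A7 | alternative 3 | 4-aryl-4H-flavene (flav-2-ene) with C4 set | c1ccccc1COc1ccc2c(c1)OC(c1cc(OCc3ccccc3)c(OCc3ccccc3)c(OCc3ccccc3)c1)=C[C@@H]2c1c(OCc3ccccc3)cc(OCc3ccccc3)c2c1O[C@H](c1cc(OCc3ccccc3)c(OCc3ccccc3)c(OCc3ccccc3)c1)[C@@H](OCc1ccccc1)C2
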